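Ring atoms are numbered C1 (acetoxy carbon), C2=C3 (E-alkene), C6 (stereocentre bearing the C15 carbinol), C8=C9 (Z-alkene), C12 and C13 (oxirane carbons) and C14. The 14-membered carbocycle is disconnected at C10–C11, the one ring bond that lies between an alkene carbon (C9) and an oxirane carbon (C12). Formed as a C10=C11 double bond, it is the only 1,2-disubstituted alkene of the macrocycle. Ring-closing metathesis of an acyclic acetate that carries a terminal (Z)-2-methylbuta-1,3-dienyl unit and a vinyloxirane therefore closes the ring with all four stereocentres and both trisubstituted alkenes already in place; diimide then saturates only this alkene.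

Key step: step 15

Remark: (R)-(+)-α-terpineol is taken as the commercial source of C6; its stereocentre maps directly onto C6 of the target, the ring methyl ketone carbon becoming C3 and the ring CH= carbon becoming C8.

Assumption: in step 9 the (R)-Tol-BINAP copper fluoride catalyst is taken to deliver the (R)-carbinol at C1; if the sense of induction proves opposite, the (S)-ligand is used.

Step 1
Reactants: 1 (R)-(+)-α-terpineol, 2-[(1R)-4-methylcyclohex-3-en-1-yl]propan-2-ol
Product: 2 triethyl{[2-((1R)-4-methylcyclohex-3-en-1-yl)propan-2-yl]oxy}silane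
Conditions: TESOTf, 2,6-lutidine, CH2Cl2, 0 °C
Reagents that add atoms: triethylsilyl trifluoromethanesulfonate, CC[Si](CC)(CC)OS(=O)(=O)C(F)(F)F
Why: Silyl triflate with lutidine is the standard silylation of a hindered tertiary alcohol, so that the later carbonyl and organometallic steps meet no free hydroxyl.

Step 2
Reactants: 2 TES ether of α-terpineol
Product: 3 (3R)-6-oxo-3-[2-(triethylsilyloxy)propan-2-yl]heptanal
Conditions: O3, CH2Cl2, −78 °C; then Me2S, −78 °C to rt
Reagents that add atoms: ozone, [O-][O+]=O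
Why: Ozonolysis with reductive work-up cleaves the only alkene to the methyl ketone (C3) and the aldehyde (C8) without touching the C6 stereocentre.

Step 3
Reactants: 3 keto aldehyde
Product: 4 (5R,7Z)-8-iodo-5-[2-(triethylsilyloxy)propan-2-yl]non-7-en-2-one
Conditions: EtPPh3I, n-BuLi, THF, 0 °C; I2, −78 °C; NaHMDS, −20 °C; then 3, −78 °C
Reagents that add atoms: ethyltriphenylphosphonium iodide, CC[P+](c1ccccc1)(c1ccccc1)c1ccccc1.[I-]; iodine, II
Why: Stork–Zhao-type Wittig olefination with the α-iodo ylide attacks the aldehyde much faster than the methyl ketone at low temperature and should give the (Z)-iodoalkene through the kinetically favoured cis-oxaphosphetane of a non-stabilised ylide.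

Step 4
Reactants: 4 (Z)-iodoalkene
Product: 5 (5R,7Z)-8-methyl-5-[2-(triethylsilyloxy)propan-2-yl]deca-7,9-dien-2-one
Conditions: tributyl(vinyl)stannane, Pd2(dba)3 (cat.), AsPh3, NMP, rt
Reagents that add atoms: tributyl(vinyl)stannane, C=C[Sn](CCCC)(CCCC)CCCC
Why: Stille coupling proceeds with retention of alkene geometry, so the vinyl carbon that becomes C10 ends up cis to C7 across C8=C9.

Step 5
Reactants: 5 dienyl methyl ketone
Product: 7 (3Z,6R)-3-methyl-6-[2-(triethylsilyloxy)propan-2-yl]deca-1,3-dien-9-yne, via enol diethyl phosphate 6 (not isolated)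
Conditions: LDA, THF, −78 °C; ClP(O)(OEt)2, −78 °C to rt; then LDA (2.3 equiv), −78 °C to rt
Reagents that add atoms: none
Why: Kinetic deprotonation on the methyl side, O-phosphorylation and base-induced elimination of the terminal enol phosphate (Negishi alkyne synthesis) turn the acetyl group into the terminal alkyne whose CH becomes C2.

Step 6
Reactants: 7 terminal alkyne
Product: 9 (2E,6R,8Z)-3,9-dimethyl-6-[2-(triethylsilyloxy)propan-2-yl]undeca-2,8,10-trien-1-ol, via alkenyldimethylalane 8 (not isolated)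
Conditions: Me3Al, Cp2ZrCl2 (cat.), H2O (1 equiv), CH2Cl2, −23 °C; then n-BuLi, (CH2O)n, THF, −78 °C to rt
Reagents that add atoms: trimethylaluminium, C[Al](C)C; paraformaldehyde (as formaldehyde), C=O
Why: Zirconium-catalysed syn-carboalumination (Negishi) places methyl on the internal and aluminium on the terminal alkyne carbon, which fixes the E-geometry of C2=C3, and the derived alanate is hydroxymethylated with retention.

Step 7
Reactants: 9 (E)-allylic alcohol
Product: 10 (2E,6R,8Z)-3,9-dimethyl-6-[2-(triethylsilyloxy)propan-2-yl]undeca-2,8,10-trienal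
Conditions: MnO2, CH2Cl2, rt
Reagents that add atoms: none
Why: MnO2 oxidises the allylic alcohol selectively to the enal and leaves the silyl ether and the diene alone (allylic oxidation).

Step 8
Reactants: 11 ethyl 3-methylbut-2-enoate
Product: 12 1-ethoxy-3-methyl-1-(trimethylsilyloxy)buta-1,3-diene
Conditions: LDA, THF, −78 °C; TMSCl, −78 °C to rt
Reagents that add atoms: chlorotrimethylsilane, C[Si](C)(C)Cl
Why: γ-Deprotonation of the senecioate and O-silylation of the dienolate give the silyl dienolate (silyl ketene acetal formation).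

Step 9
Reactants: 10 enal; 12 silyl dienolate
Product: 13 (6R)-6-[(1E,5R,7Z)-2,8-dimethyl-5-[2-(triethylsilyloxy)propan-2-yl]deca-1,7,9-trien-1-yl]-4-methyl-5,6-dihydro-2H-pyran-2-one
Conditions: Cu(OTf)2 (10 mol%), (R)-Tol-BINAP (11 mol%), tetrabutylammonium difluorotriphenylsilicate (20 mol%), THF, rt
Reagents that add atoms: none
Why: Catalytic asymmetric vinylogous Mukaiyama aldol addition through a chiral copper dienolate attacks the aldehyde at the γ-carbon, the ligand sets the C1 stereocentre, and the (Z)-configured copper aldolate acylates itself to the lactone, whose ring locks C12=C13 in the Z-geometry.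

Step 10
Reactants: 13 unsaturated δ-lactone
Product: 14 (2Z,5R,6E,10R,12Z)-3,7,13-trimethyl-10-[2-(triethylsilyloxy)propan-2-yl]pentadeca-2,6,12,14-tetraene-1,5-diol
Conditions: DIBAL-H (3 equiv), CH2Cl2, −78 to 0 °C; Rochelle salt work-up
Reagents that add atoms: none
Why: DIBAL-H reduces the unsaturated lactone in the 1,2-sense through the lactol to the diol, and the ring geometry is carried into the open-chain (Z)-allylic alcohol.

Step 11
Reactants: 14 diol
Product: 15 (2R,3E,7R,9Z)-1-[(2R,3S)-3-(hydroxymethyl)-2-methyloxiran-2-yl]-4,10-dimethyl-7-[2-(triethylsilyloxy)propan-2-yl]dodeca-3,9,11-trien-2-ol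
Conditions: Ti(OiPr)4, L-(+)-diethyl tartrate, t-BuOOH, 4 Å MS, CH2Cl2, −20 °C
Reagents that add atoms: tert-butyl hydroperoxide, CC(C)(C)OO
Why: In the Sharpless asymmetric epoxidation the titanium tartrate binds the primary allylic alcohol and L-(+)-tartrate delivers oxygen to the face that gives the (12S,13R) cis-oxirane, as for nerol; C2=C3 should be spared because (R)-C1 is the slow-reacting antipode for this tartrate and the alkene carries a cis-methyl group.

Step 12
Reactants: 15 epoxy diol
Product: 17 (2R,3E,7R,9Z)-4,10-dimethyl-1-{(2R,3S)-2-methyl-3-[(triethylsilyloxy)methyl]oxiran-2-yl}-7-[2-(triethylsilyloxy)propan-2-yl]dodeca-3,9,11-trien-2-yl acetate, via mono-silyl ether 16 (not isolated)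
Conditions: TESCl (1.05 equiv), imidazole, CH2Cl2, −78 °C; then Ac2O, Et3N, DMAP, 0 °C
Reagents that add atoms: chlorotriethylsilane, CC[Si](Cl)(CC)CC; acetic anhydride, CC(=O)OC(C)=O
Why: The unhindered primary hydroxyl is silylated selectively at low temperature and the remaining secondary allylic hydroxyl is then acetylated in the same flask (silylation followed by DMAP-catalysed acylation).

Step 13
Reactants: 17 primary TES ether acetate
Product: 18 (2R,3E,7R,9Z)-1-[(2R,3R)-3-formyl-2-methyloxiran-2-yl]-4,10-dimethyl-7-[2-(triethylsilyloxy)propan-2-yl]dodeca-3,9,11-trien-2-yl acetate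
Conditions: (COCl)2, DMSO, CH2Cl2, −78 to −30 °C; Et3N, −78 °C to rt
Reagents that add atoms: none
Why: Under Swern conditions a primary triethylsilyl ether is cleaved by the chlorosulfonium salt and oxidised directly to the aldehyde, while the tertiary silyl ether, the acetate and the oxirane are inert.

Step 14
Reactants: 18 epoxy aldehyde
Product: 19 (2R,3E,7R,9Z)-1-[(2R,3S)-3-ethenyl-2-methyloxiran-2-yl]-4,10-dimethyl-7-[2-(triethylsilyloxy)propan-2-yl]dodeca-3,9,11-trien-2-yl acetate
Conditions: Ph3PCH3Br, KHMDS, THF, 0 °C; then 18, −78 to 0 °C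
Reagents that add atoms: methyltriphenylphosphonium bromide, C[P+](c1ccccc1)(c1ccccc1)c1ccccc1.[Br-]
Why: Wittig methylenation at low temperature converts the aldehyde into the vinyl group faster than the ylide attacks the acetate, and the oxirane carbon should not epimerise because enolisation toward a three-membered ring is disfavoured.

Step 15
Reactants: 19 acyclic dienyl vinyloxirane
Product: 20 (1S,2E,4Z,7R,10E,12R,14R)-4,10,14-trimethyl-7-[2-(triethylsilyloxy)propan-2-yl]-15-oxabicyclo[12.1.0]pentadeca-2,4,10-trien-12-yl acetate (the C10=C11 didehydro macrocycle)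
Conditions: second-generation Grubbs catalyst RuCl2(=CHPh)(H2IMes)(PCy3) (10 mol%, in portions), 1,4-benzoquinone (10 mol%), CH2Cl2 (1 mM), 40 °C
Reagents that add atoms: none
Why: Ring-closing olefin metathesis (Chauvin mechanism): the ruthenium benzylidene exchanges onto one of the two monosubstituted vinyl termini, forms a ruthenacyclobutane with the other by [2+2] cycloaddition and collapses by cycloreversion to the C10=C11 alkene, the loss of ethene driving the reaction. The closest known reaction type is the diene–ene ring-closing metathesis to macrocyclic conjugated dienes used in macrolide synthesis. The 14-membered carbocycle closes by end-to-end macrocyclisation of the two terminal alkenes under high dilution. No stereocentre is formed, and the geometry of the new C10=C11 alkene is irrelevant because it is saturated in step 16. The step needs site selectivity for the two vinyl groups over C2=C3 and C8=C9 (closure onto C8=C9 would give a 12-membered ring), which their trisubstitution secures, and retention of the Z-geometry at C8=C9, for which 1,4-benzoquinone suppresses ruthenium hydride isomerisation.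

Step 16
Reactants: 20 macrocyclic triene
Product: 21 (1R,3R,4E,8R,10Z,14S)-1,5,11-trimethyl-8-[2-(triethylsilyloxy)propan-2-yl]-15-oxabicyclo[12.1.0]pentadeca-4,10-dien-3-yl acetate
Conditions: 2-nitrobenzenesulfonohydrazide, Et3N, CH2Cl2, rt
Reagents that add atoms: none
Why: Diimide generated from the sulfonyl hydrazide transfers hydrogen by a concerted syn pathway whose rate falls steeply with alkene substitution, so only the 1,2-disubstituted C10=C11 bond should be reduced while the trisubstituted alkenes, the oxirane and the acetate remain.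

Step 17
Reactants: 21 TES-protected macrocycle
Product: 22 (1R,3R,4E,8R,10Z,14S)-8-(2-hydroxypropan-2-yl)-1,5,11-trimethyl-15-oxabicyclo[12.1.0]pentadeca-4,10-dien-3-yl acetate (target)
Conditions: TBAF, AcOH (1:1), THF, 0 °C to rt
Reagents that add atoms: none
Why: Fluoride cleaves the tertiary triethylsilyl ether, and buffering with acetic acid keeps the medium from becoming basic enough to cleave or shift the acetate or open the oxirane (desilylation).

Compound list

1 | (R)-(+)-α-terpineol, 2-[(1R)-4-methylcyclohex-3-en-1-yl]propan-2-ol | CC1=CC[C@@H](CC1)C(C)(C)O | starting material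
2 | triethyl{[2-((1R)-4-methylcyclohex-3-en-1-yl)propan-2-yl]oxy}silane | CC1=CC[C@@H](CC1)C(C)(C)O[Si](CC)(CC)CC | intermediate
3 | (3R)-6-oxo-3-[2-(triethylsilyloxy)propan-2-yl]heptanal | CC(=O)CC[C@@H](C(C)(C)O[Si](CC)(CC)CC)CC=O | intermediate
4 | (5R,7Z)-8-iodo-5-[2-(triethylsilyloxy)propan-2-yl]non-7-en-2-one | CC(=O)CC[C@@H](C(C)(C)O[Si](CC)(CC)CC)C/C=C(/C)I | intermediate
5 | (5R,7Z)-8-methyl-5-[2-(triethylsilyloxy)propan-2-yl]deca-7,9-dien-2-one | CC(=O)CC[C@@H](C(C)(C)O[Si](CC)(CC)CC)C/C=C(/C)C=C | intermediate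
6 | diethyl (5R,7Z)-8-methyl-5-[2-(triethylsilyloxy)propan-2-yl]deca-1,7,9-trien-2-yl phosphate | C=C(OP(=O)(OCC)OCC)CC[C@@H](C(C)(C)O[Si](CC)(CC)CC)C/C=C(/C)C=C | intermediate (not isolated)
7 | (3Z,6R)-3-methyl-6-[2-(triethylsilyloxy)propan-2-yl]deca-1,3-dien-9-yne | C#CCC[C@@H](C(C)(C)O[Si](CC)(CC)CC)C/C=C(/C)C=C | intermediate
8 | [(1E,5R,7Z)-2,8-dimethyl-5-[2-(triethylsilyloxy)propan-2-yl]deca-1,7,9-trien-1-yl]dimethylalane | C[Al](C)/C=C(\C)CC[C@@H](C(C)(C)O[Si](CC)(CC)CC)C/C=C(/C)C=C | intermediate (not isolated)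
9 | (2E,6R,8Z)-3,9-dimethyl-6-[2-(triethylsilyloxy)propan-2-yl]undeca-2,8,10-trien-1-ol | OC/C=C(\C)CC[C@@H](C(C)(C)O[Si](CC)(CC)CC)C/C=C(/C)C=C | intermediate
10 | (2E,6R,8Z)-3,9-dimethyl-6-[2-(triethylsilyloxy)propan-2-yl]undeca-2,8,10-trienal | O=C/C=C(\C)CC[C@@H](C(C)(C)O[Si](CC)(CC)CC)C/C=C(/C)C=C | intermediate
11 | ethyl 3-methylbut-2-enoate | CCOC(=O)C=C(C)C | starting material
12 | 1-ethoxy-3-methyl-1-(trimethylsilyloxy)buta-1,3-diene | CCOC(O[Si](C)(C)C)=CC(C)=C | intermediate
13 | (6R)-6-[(1E,5R,7Z)-2,8-dimethyl-5-[2-(triethylsilyloxy)propan-2-yl]deca-1,7,9-trien-1-yl]-4-methyl-5,6-dihydro-2H-pyran-2-one | O=C1C=C(C)C[C@@H](O1)/C=C(\C)CC[C@@H](C(C)(C)O[Si](CC)(CC)CC)C/C=C(/C)C=C | intermediate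
14 | (2Z,5R,6E,10R,12Z)-3,7,13-trimethyl-10-[2-(triethylsilyloxy)propan-2-yl]pentadeca-2,6,12,14-tetraene-1,5-diol | OC/C=C(/C)C[C@@H](O)/C=C(\C)CC[C@@H](C(C)(C)O[Si](CC)(CC)CC)C/C=C(/C)C=C | intermediate
15 | (2R,3E,7R,9Z)-1-[(2R,3S)-3-(hydroxymethyl)-2-methyloxiran-2-yl]-4,10-dimethyl-7-[2-(triethylsilyloxy)propan-2-yl]dodeca-3,9,11-trien-2-ol | OC[C@@H]1O[C@]1(C)C[C@@H](O)/C=C(\C)CC[C@@H](C(C)(C)O[Si](CC)(CC)CC)C/C=C(/C)C=C | intermediate
16 | (2R,3E,7R,9Z)-4,10-dimethyl-1-{(2R,3S)-2-methyl-3-[(triethylsilyloxy)methyl]oxiran-2-yl}-7-[2-(triethylsilyloxy)propan-2-yl]dodeca-3,9,11-trien-2-ol | CC[Si](CC)(CC)OC[C@@H]1O[C@]1(C)C[C@@H](O)/C=C(\C)CC[C@@H](C(C)(C)O[Si](CC)(CC)CC)C/C=C(/C)C=C | intermediate (not isolated)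
17 | (2R,3E,7R,9Z)-4,10-dimethyl-1-{(2R,3S)-2-methyl-3-[(triethylsilyloxy)methyl]oxiran-2-yl}-7-[2-(triethylsilyloxy)propan-2-yl]dodeca-3,9,11-trien-2-yl acetate | CC[Si](CC)(CC)OC[C@@H]1O[C@]1(C)C[C@@H](OC(C)=O)/C=C(\C)CC[C@@H](C(C)(C)O[Si](CC)(CC)CC)C/C=C(/C)C=C | intermediate
18 | (2R,3E,7R,9Z)-1-[(2R,3R)-3-formyl-2-methyloxiran-2-yl]-4,10-dimethyl-7-[2-(triethylsilyloxy)propan-2-yl]dodeca-3,9,11-trien-2-yl acetate | O=C[C@@H]1O[C@]1(C)C[C@@H](OC(C)=O)/C=C(\C)CC[C@@H](C(C)(C)O[Si](CC)(CC)CC)C/C=C(/C)C=C | intermediate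
19 | (2R,3E,7R,9Z)-1-[(2R,3S)-3-ethenyl-2-methyloxiran-2-yl]-4,10-dimethyl-7-[2-(triethylsilyloxy)propan-2-yl]dodeca-3,9,11-trien-2-yl acetate | C=C[C@@H]1O[C@]1(C)C[C@@H](OC(C)=O)/C=C(\C)CC[C@@H](C(C)(C)O[Si](CC)(CC)CC)C/C=C(/C)C=C | intermediate
20 | (1S,2E,4Z,7R,10E,12R,14R)-4,10,14-trimethyl-7-[2-(triethylsilyloxy)propan-2-yl]-15-oxabicyclo[12.1.0]pentadeca-2,4,10-trien-12-yl acetate | CC(=O)O[C@H]1/C=C(\C)CC[C@@H](C(C)(C)O[Si](CC)(CC)CC)C/C=C(/C)\C=C\[C@@H]2O[C@]2(C)C1 | intermediate
21 | (1R,3R,4E,8R,10Z,14S)-1,5,11-trimethyl-8-[2-(triethylsilyloxy)propan-2-yl]-15-oxabicyclo[12.1.0]pentadeca-4,10-dien-3-yl acetate | CC(=O)O[C@H]1/C=C(\C)CC[C@@H](C(C)(C)O[Si](CC)(CC)CC)C/C=C(/C)CC[C@@H]2O[C@]2(C)C1 | intermediate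
22 | (1R,3R,4E,8R,10Z,14S)-8-(2-hydroxypropan-2-yl)-1,5,11-trimethyl-15-oxabicyclo[12.1.0]pentadeca-4,10-dien-3-yl acetate | CC(=O)O[C@H]1/C=C(\C)CC[C@@H](C(C)(C)O)C/C=C(/C)CC[C@@H]2O[C@]2(C)C1 | target

Total step count: 17. Longest linear sequence: 16 (steps 1 to 7 and 9 to 17; step 8 prepares the dienolate on a side branch).

Steps most likely to fail

Step 15 (macrocyclic diene–ene metathesis). The catalyst may be held as an unreactive conjugated ruthenium vinylcarbene at the diene terminus, or cross-metathesis oligomerisation and closure onto the internal C8=C9 alkene may outrun macrocyclisation. Fallback, relay ring-closing metathesis, which changes where and in which order the carbene is formed: setting out from 18, Wittig reaction with the ylide of (hex-5-en-1-yl)triphenylphosphonium bromide (KHMDS, THF, −78 °C) would give the relay substrate (2R,3E,7R,9Z)-1-{(2R,3S)-3-[(1Z)-hepta-1,6-dien-1-yl]-2-methyloxiran-2-yl}-4,10-dimethyl-7-[2-(triethylsilyloxy)propan-2-yl]dodeca-3,9,11-trien-2-yl acetate F1. Ruthenium would load at the unhindered terminal alkene of the relay arm, expel cyclopentene and thereby be delivered as the alkylidene to C11, which then only has to capture the diene terminus. The fallback comes back to the route at 20.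

Step 9 (asymmetric vinylogous aldol with lactonisation). Facial discrimination on a β,β-disubstituted enal may be insufficient, the enal may isomerise at C2=C3 before addition, or the aldolate may fail to close to the lactone. Fallback, stepwise construction of the lactone by aldol, acylation and intramolecular olefination: setting out from 10, a Ti(OiPr)4/chiral binaphthol-derived ligand-catalysed enantioselective addition of 2-methoxypropene (acetone aldol equivalent) would give the enol ether (4R,5E,9R,11Z)-2-methoxy-6,12-dimethyl-9-[2-(triethylsilyloxy)propan-2-yl]tetradeca-1,5,11,13-tetraen-4-ol F2. Mild acid would hydrolyse it to the hydroxy ketone (4R,5E,9R,11Z)-4-hydroxy-6,12-dimethyl-9-[2-(triethylsilyloxy)propan-2-yl]tetradeca-5,11,13-trien-2-one F3. Esterification with diethylphosphonoacetic acid (DCC, DMAP) would give (4R,5E,9R,11Z)-6,12-dimethyl-2-oxo-9-[2-(triethylsilyloxy)propan-2-yl]tetradeca-5,11,13-trien-4-yl 2-(diethoxyphosphoryl)acetate F4. Intramolecular Horner–Wadsworth–Emmons reaction (LiCl, DBU, MeCN) would close the Z-locked lactone, and the fallback comes back to the route at 13.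

Step 3 (Z-selective iodo-olefination of the keto aldehyde). The Z-selectivity may erode, and the basic ylide may enolise the keto aldehyde and trigger intramolecular aldol condensation. Fallback, phosphonate-based Z-olefination with later methylenation: setting out from 3, Still–Gennari olefination with methyl 2-[bis(2,2,2-trifluoroethoxy)phosphoryl]propanoate (KHMDS, 18-crown-6, THF, −78 °C), which is chemoselective for the aldehyde, would give methyl (2Z,5R)-2-methyl-8-oxo-5-[2-(triethylsilyloxy)propan-2-yl]non-2-enoate F5. DIBAL-H would reduce ester and ketone to (2Z,5R)-2-methyl-5-[2-(triethylsilyloxy)propan-2-yl]non-2-ene-1,8-diol F6 (C8 epimers). Buffered Dess–Martin oxidation would give (2Z,5R)-2-methyl-8-oxo-5-[2-(triethylsilyloxy)propan-2-yl]non-2-enal F7. Methylenation of the aldehyde alone with one equivalent of Ph3P=CH2 at −78 °C brings the fallback back to the route at 5.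

Further compounds

F1 | step 15 | (2R,3E,7R,9Z)-1-{(2R,3S)-3-[(1Z)-hepta-1,6-dien-1-yl]-2-methyloxiran-2-yl}-4,10-dimethyl-7-[2-(triethylsilyloxy)propan-2-yl]dodeca-3,9,11-trien-2-yl acetate | C=CCCC/C=C\[C@@H]1O[C@]1(C)C[C@@H](OC(C)=O)/C=C(\C)CC[C@@H](C(C)(C)O[Si](CC)(CC)CC)C/C=C(/C)C=C
F2 | step 9 | (4R,5E,9R,11Z)-2-methoxy-6,12-dimethyl-9-[2-(triethylsilyloxy)propan-2-yl]tetradeca-1,5,11,13-tetraen-4-ol | C=C(OC)C[C@@H](O)/C=C(\C)CC[C@@H](C(C)(C)O[Si](CC)(CC)CC)C/C=C(/C)C=C
F3 | step 9 | (4R,5E,9R,11Z)-4-hydroxy-6,12-dimethyl-9-[2-(triethylsilyloxy)propan-2-yl]tetradeca-5,11,13-trien-2-one | CC(=O)C[C@@H](O)/C=C(\C)CC[C@@H](C(C)(C)O[Si](CC)(CC)CC)C/C=C(/C)C=C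
F4 | step 9 | (4R,5E,9R,11Z)-6,12-dimethyl-2-oxo-9-[2-(triethylsilyloxy)propan-2-yl]tetradeca-5,11,13-trien-4-yl 2-(diethoxyphosphoryl)acetate | CCOP(=O)(OCC)CC(=O)O[C@H](CC(C)=O)/C=C(\C)CC[C@@H](C(C)(C)O[Si](CC)(CC)CC)C/C=C(/C)C=C
F5 | step 3 | methyl (2Z,5R)-2-methyl-8-oxo-5-[2-(triethylsilyloxy)propan-2-yl]non-2-enoate | CC(=O)CC[C@@H](C(C)(C)O[Si](CC)(CC)CC)C/C=C(/C)C(=O)OC
F6 | step 3 | (2Z,5R)-2-methyl-5-[2-(triethylsilyloxy)propan-2-yl]non-2-ene-1,8-diol | CC(O)CC[C@@H](C(C)(C)O[Si](CC)(CC)CC)C/C=C(/C)CO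
F7 | step 3 | (2Z,5R)-2-methyl-8-oxo-5-[2-(triethylsilyloxy)propan-2-yl]non-2-enal | CC(=O)CC[C@@H](C(C)(C)O[Si](CC)(CC)CC)C/C=C(/C)C=O
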